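**Retrosynthetic overview**
1. The last C–C bond made is C12–C13, the centre of the chain: a right-half C16 allylic phenyl sulfone (C1–C12) is alkylated by a left-half C16 oxiranylmethyl triflate (C13–C24), and the sulfonyl group is removed in the final step.
2. There is one ring, the oxirane. It is made on the left half before the union, by Sharpless epoxidation of the E allylic alcohol (sets 14R,15R).
3. Each half has a Roche-ester-derived end (ester → ketone → methylenation; CH2OH → CH2MgBr) that is joined by Cu-catalysed coupling to one common C5 allylic bromide made from prenol.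
4. The right half takes a second copy of the C5 bromide by sulfone alkylation and desulfonylation; the left half takes its homoprenyl group from 5-bromo-2-methylpent-2-ene.

Assumption: the backbone is numbered C1 (isopropenyl CH2) to C24, so the target is 3S,6E,10E,14R,15R,18R; TBS = tert-butyldimethylsilyl, Tf = trifluoromethanesulfonyl.

**Common C5 bromide**

Step 1
Reactants: 1 prenol (3-methylbut-2-en-1-ol)
Product: 2 prenyl TBS ether
Conditions: TBSCl, imidazole, CH2Cl2, 0 °C → rt
Reagents that add atoms: tert-butyldimethylsilyl chloride, CC(C)(C)[Si](C)(C)Cl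
Why: Silyl ether formation protects the primary allylic alcohol so that the distal methyl group can be oxidised and the unit later used as an electrophile.

Step 2
Reactants: 2 prenyl TBS ether
Product: 3 (E)-4-(TBS-oxy)-2-methylbut-2-en-1-ol
Conditions: SeO2 (0.5 equiv), t-BuOOH, salicylic acid (cat.), CH2Cl2, rt
Reagents that add atoms: tert-butyl hydroperoxide, CC(C)(C)OO (oxygen relayed by selenium dioxide, O=[Se]=O)
Why: SeO2 allylic oxidation (ene reaction then [2,3]-shift) attacks only the E methyl group of the trisubstituted alkene, which fixes the E geometry of every later C5 unit.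

Step 3
Reactants: 3 (E)-4-(TBS-oxy)-2-methylbut-2-en-1-ol
Product: 4 (E)-4-bromo-3-methylbut-2-enyl TBS ether
Conditions: CBr4, PPh3, CH2Cl2, 0 °C
Reagents that add atoms: carbon tetrabromide, BrC(Br)(Br)Br
Why: The Appel reaction replaces the primary allylic hydroxyl by bromide in a neutral SN2 process that leaves the E alkene and the silyl ether untouched.

**Right half (C1–C12)**

Step 4
Reactants: 5 methyl (S)-3-hydroxy-2-methylpropanoate
Product: 6 methyl (S)-3-(TBS-oxy)-2-methylpropanoate
Conditions: TBSCl, imidazole, DMF, rt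
Reagents that add atoms: tert-butyldimethylsilyl chloride, CC(C)(C)[Si](C)(C)Cl
Why: Silylation of the primary alcohol protects it for the organomagnesium steps, and the C3 stereocentre is taken unchanged from the Roche ester.

Step 5
Reactants: 6 methyl (S)-3-(TBS-oxy)-2-methylpropanoate
Product: 7 (S)-3-(TBS-oxy)-N-methoxy-N,2-dimethylpropanamide
Conditions: MeNH(OMe)·HCl, i-PrMgCl, THF, −20 → 0 °C
Reagents that add atoms: N,O-dimethylhydroxylamine hydrochloride, CNOC.Cl
Why: Weinreb amide formation by aminolysis of the ester with the magnesium amide is faster than enolisation, so the α-stereocentre is kept.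

Step 6
Reactants: 7 (S)-3-(TBS-oxy)-N-methoxy-N,2-dimethylpropanamide
Product: 8 (S)-4-(TBS-oxy)-3-methylbutan-2-one
Conditions: MeMgBr, THF, 0 °C; aq NH4Cl
Reagents that add atoms: methylmagnesium bromide, C[Mg]Br
Why: In the Weinreb ketone synthesis the chelated tetrahedral adduct stops the Grignard addition at the ketone, and the cold, brief conditions do not epimerise the α-centre.

Step 7
Reactants: 8 (S)-4-(TBS-oxy)-3-methylbutan-2-one
Product: 9 (R)-2,3-dimethylbut-3-enyl TBS ether
Conditions: Cp2TiMe2, toluene, 65 °C, dark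
Reagents that add atoms: dimethyltitanocene, C[Ti](C)(C1C=CC=C1)C1C=CC=C1
Why: Petasis methylenation (titanium carbene, [2+2] then retro-[2+2]) is non-basic, so the ketone becomes the 1,1-disubstituted alkene without epimerisation or β-elimination of the silyloxy group (the descriptor changes only through CIP priorities).

Step 8
Reactants: 9 (R)-2,3-dimethylbut-3-enyl TBS ether
Product: 10 (R)-2,3-dimethylbut-3-en-1-ol
Conditions: TBAF, THF, 0 °C → rt
Reagents that add atoms: none
Why: Fluoride-driven desilylation frees the primary alcohol and nothing else in the molecule reacts.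

Step 9
Reactants: 10 (R)-2,3-dimethylbut-3-en-1-ol
Product: 11 (R)-4-bromo-2,3-dimethylbut-1-ene
Conditions: PPh3, NBS, CH2Cl2, −20 → 0 °C
Reagents that add atoms: N-bromosuccinimide, O=C1CCC(=O)N1Br
Why: Appel-type bromination is an SN2 displacement at the primary carbon, one atom away from the stereocentre, which is therefore retained.

Step 10
Reactants: 11 (R)-4-bromo-2,3-dimethylbut-1-ene; 4 (E)-4-bromo-3-methylbut-2-enyl TBS ether
Product: 13 (2E,6S)-3,6,7-trimethylocta-2,7-dienyl TBS ether, via (R)-(2,3-dimethylbut-3-enyl)magnesium bromide 12 (not isolated)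
Conditions: Mg, THF, 40 °C; then 4, Li2CuCl4 (3 mol %), THF, −20 → 0 °C
Reagents that add atoms: none
Why: Cu-catalysed Grignard cross-coupling (Kochi type) with the primary allylic bromide goes by direct SN2 substitution under these conditions, which forms C4–C5 with the E alkene retained and the stereocentre carried in from 11.

Step 11
Reactants: 13 (2E,6S)-3,6,7-trimethylocta-2,7-dienyl TBS ether
Product: 14 (2E,6S)-3,6,7-trimethylocta-2,7-dien-1-ol
Conditions: TBAF, THF, rt
Reagents that add atoms: none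
Why: Fluoride desilylation releases the allylic alcohol without touching the alkenes.

Step 12
Reactants: 14 (2E,6S)-3,6,7-trimethylocta-2,7-dien-1-ol
Product: 15 (3S,6E)-8-bromo-2,3,6-trimethylocta-1,6-diene
Conditions: CBr4, PPh3, CH2Cl2, −20 → 0 °C
Reagents that add atoms: carbon tetrabromide, BrC(Br)(Br)Br
Why: The Appel reaction gives the primary allylic bromide under neutral conditions without allylic transposition or isomerisation of the isopropenyl group.

Step 13
Reactants: 15 (3S,6E)-8-bromo-2,3,6-trimethylocta-1,6-diene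
Product: 16 (2E,6S)-3,6,7-trimethylocta-2,7-dienyl phenyl sulfone
Conditions: PhSO2Na, DMF, rt
Reagents that add atoms: sodium benzenesulfinate, [Na+].[O-]S(=O)c1ccccc1
Why: SN2 S-alkylation of the sulfinate by the primary allylic bromide gives the allylic sulfone with the E alkene intact.

Step 14
Reactants: 16 (2E,6S)-3,6,7-trimethylocta-2,7-dienyl phenyl sulfone; 4 (E)-4-bromo-3-methylbut-2-enyl TBS ether
Product: 18 (2E,6E,10S)-3,7,10,11-tetramethyl-5-(phenylsulfonyl)dodeca-2,6,11-trienyl TBS ether (both epimers at the sulfonyl carbon), via α-lithio sulfone 17 (not isolated)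
Conditions: n-BuLi, THF, −78 °C; then 4, −78 → −20 °C
Reagents that add atoms: none
Why: α-Alkylation of the sulfone-stabilised allyl anion by the allylic bromide (Julia/Biellmann-type sulfone coupling) forms C8–C9 regioselectively without moving either double bond, and the new sulfonyl-bearing centre is removed in the next step.

Step 15
Reactants: 18 (2E,6E,10S)-3,7,10,11-tetramethyl-5-(phenylsulfonyl)dodeca-2,6,11-trienyl TBS ether
Product: 19 (2E,6E,10S)-3,7,10,11-tetramethyldodeca-2,6,11-trienyl TBS ether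
Conditions: PdCl2(dppp) (5 mol %), LiBHEt3, THF, 0 °C
Reagents that add atoms: none
Why: In this Pd-catalysed hydride desulfonylation the π-allylpalladium intermediate takes hydride at its less substituted terminus, so the trisubstituted E alkene is regenerated in place and the allylic silyl ether is inert.

Step 16
Reactants: 19 (2E,6E,10S)-3,7,10,11-tetramethyldodeca-2,6,11-trienyl TBS ether
Product: 20 (2E,6E,10S)-3,7,10,11-tetramethyldodeca-2,6,11-trien-1-ol
Conditions: TBAF, THF, rt
Reagents that add atoms: none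
Why: Fluoride desilylation releases the allylic alcohol.

Step 17
Reactants: 20 (2E,6E,10S)-3,7,10,11-tetramethyldodeca-2,6,11-trien-1-ol
Product: 21 (3S,6E,10E)-12-bromo-2,3,6,10-tetramethyldodeca-1,6,10-triene
Conditions: CBr4, PPh3, CH2Cl2, −20 → 0 °C
Reagents that add atoms: carbon tetrabromide, BrC(Br)(Br)Br
Why: The Appel reaction converts the primary allylic alcohol into the bromide without transposition, as for farnesol-type alcohols.

Step 18
Reactants: 21 (3S,6E,10E)-12-bromo-2,3,6,10-tetramethyldodeca-1,6,10-triene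
Product: 22 (2E,6E,10S)-3,7,10,11-tetramethyldodeca-2,6,11-trienyl phenyl sulfone
Conditions: PhSO2Na, DMF, rt
Reagents that add atoms: sodium benzenesulfinate, [Na+].[O-]S(=O)c1ccccc1
Why: SN2 S-alkylation of the sulfinate gives the right-half allylic sulfone, whose α-carbon is the future C12.

**Left half (C13–C24)**

Step 19
Reactants: 23 methyl (R)-3-hydroxy-2-methylpropanoate
Product: 24 methyl (R)-3-(TBS-oxy)-2-methylpropanoate
Conditions: TBSCl, imidazole, DMF, rt
Reagents that add atoms: tert-butyldimethylsilyl chloride, CC(C)(C)[Si](C)(C)Cl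
Why: Silylation protects the primary alcohol, and the C18 stereocentre is taken unchanged from the (R)-Roche ester.

Step 20
Reactants: 24 methyl (R)-3-(TBS-oxy)-2-methylpropanoate
Product: 25 (R)-3-(TBS-oxy)-N-methoxy-N,2-dimethylpropanamide
Conditions: MeNH(OMe)·HCl, i-PrMgCl, THF, −20 → 0 °C
Reagents that add atoms: N,O-dimethylhydroxylamine hydrochloride, CNOC.Cl
Why: Weinreb amide formation by the magnesium amide proceeds without enolisation, so the α-stereocentre is kept.

Step 21
Reactants: 25 (R)-3-(TBS-oxy)-N-methoxy-N,2-dimethylpropanamide; 26 5-bromo-2-methylpent-2-ene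
Product: 28 (R)-1-(TBS-oxy)-2,7-dimethyloct-6-en-3-one, via (4-methylpent-3-enyl)magnesium bromide 27 (not isolated)
Conditions: Mg, THF, rt → 40 °C; then 25, THF, 0 °C; aq NH4Cl
Reagents that add atoms: none
Why: Weinreb ketone synthesis with the homoprenyl Grignard reagent stops at the ketone through the chelated adduct and attaches C20–C24 without disturbing the α-centre.

Step 22
Reactants: 28 (R)-1-(TBS-oxy)-2,7-dimethyloct-6-en-3-one
Product: 29 (S)-2,7-dimethyl-3-methylideneoct-6-enyl TBS ether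
Conditions: Cp2TiMe2, toluene, 65 °C, dark
Reagents that add atoms: dimethyltitanocene, C[Ti](C)(C1C=CC=C1)C1C=CC=C1
Why: Non-basic Petasis methylenation installs the C19 methylidene group without epimerising C18 (the descriptor changes only through CIP priorities).

Step 23
Reactants: 29 (S)-2,7-dimethyl-3-methylideneoct-6-enyl TBS ether
Product: 30 (S)-2,7-dimethyl-3-methylideneoct-6-en-1-ol
Conditions: TBAF, THF, rt
Reagents that add atoms: none
Why: Fluoride desilylation frees the primary alcohol.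

Step 24
Reactants: 30 (S)-2,7-dimethyl-3-methylideneoct-6-en-1-ol
Product: 31 (S)-8-bromo-2,7-dimethyl-6-methylideneoct-2-ene
Conditions: PPh3, NBS, CH2Cl2, −20 → 0 °C
Reagents that add atoms: N-bromosuccinimide, O=C1CCC(=O)N1Br
Why: Appel-type SN2 bromination at the primary carbon leaves the adjacent stereocentre and both alkenes untouched.

Step 25
Reactants: 31 (S)-8-bromo-2,7-dimethyl-6-methylideneoct-2-ene; 4 (E)-4-bromo-3-methylbut-2-enyl TBS ether
Product: 33 (2E,6R)-3,6,11-trimethyl-7-methylidenedodeca-2,10-dienyl TBS ether, via (S)-(2,7-dimethyl-3-methylideneoct-6-enyl)magnesium bromide 32 (not isolated)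
Conditions: Mg, THF, 40 °C; then 4, Li2CuCl4 (3 mol %), THF, −20 → 0 °C
Reagents that add atoms: none
Why: Cu-catalysed Grignard cross-coupling (Kochi type) substitutes the primary allylic bromide directly, which forms C16–C17 with the E alkene retained and C18 carried in from 31.

Step 26
Reactants: 33 (2E,6R)-3,6,11-trimethyl-7-methylidenedodeca-2,10-dienyl TBS ether
Product: 34 (2E,6R)-3,6,11-trimethyl-7-methylidenedodeca-2,10-dien-1-ol
Conditions: TBAF, THF, rt
Reagents that add atoms: none
Why: Fluoride desilylation gives the E allylic alcohol needed to direct the epoxidation.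

Step 27
Reactants: 34 (2E,6R)-3,6,11-trimethyl-7-methylidenedodeca-2,10-dien-1-ol
Product: 35 {(2R,3R)-3-[(3R)-3,8-dimethyl-4-methylidenenon-7-enyl]-3-methyloxiran-2-yl}methanol
Conditions: Ti(OiPr)4 (10 mol %), D-(−)-diethyl tartrate (12 mol %), t-BuOOH, 4 Å molecular sieves, CH2Cl2, −20 °C
Reagents that add atoms: tert-butyl hydroperoxide, CC(C)(C)OO
Why: Sharpless asymmetric epoxidation oxidises only the alkene of the allylic alcohol, and D-(−)-diethyl tartrate delivers oxygen to the face that gives the (2R,3R) trans-epoxide (C14 R, C15 R) from the E alkene.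

Step 28
Reactants: 35 {(2R,3R)-3-[(3R)-3,8-dimethyl-4-methylidenenon-7-enyl]-3-methyloxiran-2-yl}methanol
Product: 36 {(2R,3R)-3-[(3R)-3,8-dimethyl-4-methylidenenon-7-enyl]-3-methyloxiran-2-yl}methyl trifluoromethanesulfonate
Conditions: Tf2O, 2,6-lutidine, CH2Cl2, −78 °C; used at once
Reagents that add atoms: trifluoromethanesulfonic anhydride, O=S(=O)(OS(=O)(=O)C(F)(F)F)C(F)(F)F
Why: O-Triflation of the primary alcohol with a hindered base at −78 °C gives the activated electrophile without opening the oxirane.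

**Union of the halves**

Step 29
Reactants: 22 (2E,6E,10S)-3,7,10,11-tetramethyldodeca-2,6,11-trienyl phenyl sulfone; 36 {(2R,3R)-3-[(3R)-3,8-dimethyl-4-methylidenenon-7-enyl]-3-methyloxiran-2-yl}methyl trifluoromethanesulfonate
Product: 38 (2R,3R)-2-[(3R)-3,8-dimethyl-4-methylidenenon-7-enyl]-2-methyl-3-[(3E,7E,11S)-4,8,11,12-tetramethyl-2-(phenylsulfonyl)trideca-3,7,12-trienyl]oxirane (both epimers at the sulfonyl carbon), via α-lithio sulfone 37 (not isolated)
Conditions: n-BuLi (1.0 equiv), THF, −78 °C; then 36 (1.05 equiv), THF, −78 °C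
Reagents that add atoms: none
Why: SN2 alkylation of the sulfone-stabilised allyl anion at the primary triflate is far faster at −78 °C than attack on the trisubstituted oxirane, so the two C16 halves are joined at C12–C13 with all four stereocentres intact.

Step 30
Reactants: 38 (2R,3R)-2-[(3R)-3,8-dimethyl-4-methylidenenon-7-enyl]-2-methyl-3-[(3E,7E,11S)-4,8,11,12-tetramethyl-2-(phenylsulfonyl)trideca-3,7,12-trienyl]oxirane
Product: 39 (2R,3R)-2-[(3R)-3,8-dimethyl-4-methylidenenon-7-enyl]-2-methyl-3-[(3E,7E,11S)-4,8,11,12-tetramethyltrideca-3,7,12-trienyl]oxirane (CNP0306316.1)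
Conditions: PdCl2(dppp) (10 mol %), LiBHEt3 (2 equiv), THF, −10 → 0 °C
Reagents that add atoms: none
Why: Pd-catalysed hydride desulfonylation through the π-allylpalladium intermediate puts hydrogen on C12 (the less substituted terminus) and keeps the 10E alkene, while the hindered trisubstituted oxirane should survive the short cold exposure to hydride.

**Compound list**
1 | prenol (3-methylbut-2-en-1-ol) | CC(C)=CCO | starting material
2 | tert-butyldimethyl[(3-methylbut-2-en-1-yl)oxy]silane | CC(C)=CCO[Si](C)(C)C(C)(C)C | intermediate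
3 | (E)-4-[(tert-butyldimethylsilyl)oxy]-2-methylbut-2-en-1-ol | OC/C(C)=C/CO[Si](C)(C)C(C)(C)C | intermediate
4 | (E)-[(4-bromo-3-methylbut-2-en-1-yl)oxy](tert-butyl)dimethylsilane | BrC/C(C)=C/CO[Si](C)(C)C(C)(C)C | intermediate
5 | methyl (S)-3-hydroxy-2-methylpropanoate | OC[C@H](C)C(=O)OC | starting material
6 | methyl (S)-3-[(tert-butyldimethylsilyl)oxy]-2-methylpropanoate | CC(C)(C)[Si](C)(C)OC[C@H](C)C(=O)OC | intermediate
7 | (S)-3-[(tert-butyldimethylsilyl)oxy]-N-methoxy-N,2-dimethylpropanamide | CC(C)(C)[Si](C)(C)OC[C@H](C)C(=O)N(C)OC | intermediate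
8 | (S)-4-[(tert-butyldimethylsilyl)oxy]-3-methylbutan-2-one | CC(C)(C)[Si](C)(C)OC[C@H](C)C(C)=O | intermediate
9 | (R)-tert-butyl[(2,3-dimethylbut-3-en-1-yl)oxy]dimethylsilane | CC(C)(C)[Si](C)(C)OC[C@H](C)C(C)=C | intermediate
10 | (R)-2,3-dimethylbut-3-en-1-ol | OC[C@H](C)C(C)=C | intermediate
11 | (R)-4-bromo-2,3-dimethylbut-1-ene | BrC[C@H](C)C(C)=C | intermediate
12 | (R)-(2,3-dimethylbut-3-en-1-yl)magnesium bromide | Br[Mg]C[C@H](C)C(C)=C | intermediate
13 | tert-butyldimethyl{[(2E,6S)-3,6,7-trimethylocta-2,7-dien-1-yl]oxy}silane | C=C(C)[C@@H](C)CC/C(C)=C/CO[Si](C)(C)C(C)(C)C | intermediate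
14 | (2E,6S)-3,6,7-trimethylocta-2,7-dien-1-ol | C=C(C)[C@@H](C)CC/C(C)=C/CO | intermediate
15 | (3S,6E)-8-bromo-2,3,6-trimethylocta-1,6-diene | C=C(C)[C@@H](C)CC/C(C)=C/CBr | intermediate
16 | {[(2E,6S)-3,6,7-trimethylocta-2,7-dien-1-yl]sulfonyl}benzene | C=C(C)[C@@H](C)CC/C(C)=C/CS(=O)(=O)c1ccccc1 | intermediate
17 | α-lithio derivative of 16 (lithium on the sulfonyl-bearing carbon) | C=C(C)[C@@H](C)CC/C(C)=C/C([Li])S(=O)(=O)c1ccccc1 | intermediate
18 | tert-butyldimethyl{[(2E,6E,10S)-3,7,10,11-tetramethyl-5-(phenylsulfonyl)dodeca-2,6,11-trien-1-yl]oxy}silane (both C5 epimers) | C=C(C)[C@@H](C)CC/C(C)=C/C(C/C(C)=C/CO[Si](C)(C)C(C)(C)C)S(=O)(=O)c1ccccc1 | intermediate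
19 | tert-butyldimethyl{[(2E,6E,10S)-3,7,10,11-tetramethyldodeca-2,6,11-trien-1-yl]oxy}silane | C=C(C)[C@@H](C)CC/C(C)=C/CC/C(C)=C/CO[Si](C)(C)C(C)(C)C | intermediate
20 | (2E,6E,10S)-3,7,10,11-tetramethyldodeca-2,6,11-trien-1-ol | C=C(C)[C@@H](C)CC/C(C)=C/CC/C(C)=C/CO | intermediate
21 | (3S,6E,10E)-12-bromo-2,3,6,10-tetramethyldodeca-1,6,10-triene | C=C(C)[C@@H](C)CC/C(C)=C/CC/C(C)=C/CBr | intermediate
22 | {[(2E,6E,10S)-3,7,10,11-tetramethyldodeca-2,6,11-trien-1-yl]sulfonyl}benzene | C=C(C)[C@@H](C)CC/C(C)=C/CC/C(C)=C/CS(=O)(=O)c1ccccc1 | intermediate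
23 | methyl (R)-3-hydroxy-2-methylpropanoate | OC[C@@H](C)C(=O)OC | starting material
24 | methyl (R)-3-[(tert-butyldimethylsilyl)oxy]-2-methylpropanoate | CC(C)(C)[Si](C)(C)OC[C@@H](C)C(=O)OC | intermediate
25 | (R)-3-[(tert-butyldimethylsilyl)oxy]-N-methoxy-N,2-dimethylpropanamide | CC(C)(C)[Si](C)(C)OC[C@@H](C)C(=O)N(C)OC | intermediate
26 | 5-bromo-2-methylpent-2-ene | CC(C)=CCCBr | starting material
27 | (4-methylpent-3-en-1-yl)magnesium bromide | CC(C)=CCC[Mg]Br | intermediate
28 | (R)-1-[(tert-butyldimethylsilyl)oxy]-2,7-dimethyloct-6-en-3-one | CC(C)(C)[Si](C)(C)OC[C@@H](C)C(=O)CCC=C(C)C | intermediate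
29 | (S)-tert-butyl[(2,7-dimethyl-3-methylideneoct-6-en-1-yl)oxy]dimethylsilane | CC(C)(C)[Si](C)(C)OC[C@@H](C)C(=C)CCC=C(C)C | intermediate
30 | (S)-2,7-dimethyl-3-methylideneoct-6-en-1-ol | OC[C@@H](C)C(=C)CCC=C(C)C | intermediate
31 | (S)-8-bromo-2,7-dimethyl-6-methylideneoct-2-ene | BrC[C@@H](C)C(=C)CCC=C(C)C | intermediate
32 | (S)-(2,7-dimethyl-3-methylideneoct-6-en-1-yl)magnesium bromide | Br[Mg]C[C@@H](C)C(=C)CCC=C(C)C | intermediate
33 | tert-butyldimethyl{[(2E,6R)-3,6,11-trimethyl-7-methylidenedodeca-2,10-dien-1-yl]oxy}silane | C=C(CCC=C(C)C)[C@H](C)CC/C(C)=C/CO[Si](C)(C)C(C)(C)C | intermediate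
34 | (2E,6R)-3,6,11-trimethyl-7-methylidenedodeca-2,10-dien-1-ol | C=C(CCC=C(C)C)[C@H](C)CC/C(C)=C/CO | intermediate
35 | {(2R,3R)-3-[(3R)-3,8-dimethyl-4-methylidenenon-7-en-1-yl]-3-methyloxiran-2-yl}methanol | C=C(CCC=C(C)C)[C@H](C)CC[C@@]1(C)O[C@@H]1CO | intermediate
36 | {(2R,3R)-3-[(3R)-3,8-dimethyl-4-methylidenenon-7-en-1-yl]-3-methyloxiran-2-yl}methyl trifluoromethanesulfonate | C=C(CCC=C(C)C)[C@H](C)CC[C@@]1(C)O[C@@H]1COS(=O)(=O)C(F)(F)F | intermediate
37 | α-lithio derivative of 22 (lithium on the sulfonyl-bearing carbon) | C=C(C)[C@@H](C)CC/C(C)=C/CC/C(C)=C/C([Li])S(=O)(=O)c1ccccc1 | intermediate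
38 | (2R,3R)-2-[(3R)-3,8-dimethyl-4-methylidenenon-7-en-1-yl]-2-methyl-3-[(3E,7E,11S)-4,8,11,12-tetramethyl-2-(phenylsulfonyl)trideca-3,7,12-trien-1-yl]oxirane (both epimers at the sulfonyl carbon) | C=C(CCC=C(C)C)[C@H](C)CC[C@@]1(C)O[C@@H]1CC(/C=C(\C)CC/C=C(\C)CC[C@H](C)C(=C)C)S(=O)(=O)c1ccccc1 | intermediate
39 | (2R,3R)-2-[(3R)-3,8-dimethyl-4-methylidenenon-7-en-1-yl]-2-methyl-3-[(3E,7E,11S)-4,8,11,12-tetramethyltrideca-3,7,12-trien-1-yl]oxirane (CNP0306316.1) | C=C(CCC=C(C)C)[C@H](C)CC[C@@]1(C)O[C@@H]1CC/C=C(\C)CC/C=C(\C)CC[C@H](C)C(=C)C | target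

**Step count and weak points**

Total step count: 30. Longest linear sequence: 17 steps (steps 4–18 from Roche ester 5 to sulfone 22, then steps 29 and 30).

Step 29 is the most likely to fail. The oxiranylmethyl triflate 36 is labile, and the lithio sulfone 37 may attack the oxirane or, after proton transfer, close a cyclopropane. The fallback sets out from 34, uses 37 again, and rejoins the route at 39. It makes the C12–C13 bond by opening a terminal epoxide and forms the trisubstituted oxirane last. Alcohol 34 is epoxidised with the enantiomeric catalyst (Ti(OiPr)4, L-(+)-diethyl tartrate, t-BuOOH) to the (2S,3S)-epoxy alcohol F1. Dilute HClO4 in THF–H2O at 0 °C then lets water enter at the tertiary carbon with inversion, giving the (2S,3R)-triol F2. TsCl/pyridine at 0 °C sulfonylates only the primary hydroxyl to give the monotosylate F3, and K2CO3/MeOH closes it to the terminal epoxide F4, which still carries the tertiary alcohol. Lithio sulfone 37 (2.2 equiv, THF–HMPA, −78 → 0 °C) opens F4 at its CH2 terminus to give the hydroxy sulfone F5. PdCl2(dppp)/LiBHEt3 removes the sulfonyl group while no oxirane is present and gives the (14S,15R)-diol F6. MsCl/pyridine esterifies only the secondary hydroxyl to give the mesylate F7. K2CO3/MeOH then closes the oxirane with inversion at C14, which restores the 14R,15R configuration of 39.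

Step 30 is the second risk, because LiBHEt3 can reduce the oxirane that sits two carbons from the allyl unit. The fallback sets out from 3, uses 37 again, and rejoins the route at 39. It takes the sulfonyl group off before any oxirane exists and attaches the left end last. Alcohol 3 is silylated (TBDPSCl, imidazole) to the bis-silyl ether F8, and PPTS/EtOH removes only the TBS group to give the allylic alcohol F9. CBr4/PPh3 gives the transposed C5 bromide F10. Alkylation of 37 with F10 (THF, −78 °C), an ordinary sulfone/allylic bromide coupling that forms C12–C13, gives the C21 sulfone F11. PdCl2(dppp)/LiBHEt3 gives the C21 silyl ether F12, and TBAF gives the C21 allylic alcohol F13. Sharpless epoxidation (Ti(OiPr)4, D-(−)-diethyl tartrate, t-BuOOH) gives the (2R,3R)-epoxy alcohol F14, and Tf2O/2,6-lutidine at −78 °C gives the epoxy triflate F15. Grignard reagent 32 with CuBr·SMe2 (10 mol %) in THF at −78 → −20 °C then displaces the triflate to form C16–C17 and gives 39.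

Step 10 is the third risk: the Cu-catalysed coupling may give some SN2′ product, and the Grignard reagent 12 is small and volatile. The fallback sets out from 11 and rejoins the route at 14. It builds the E trisubstituted alkene by alkyne carbometalation in place of allylic substitution. Lithiated 1-(trimethylsilyl)propyne (n-BuLi, THF, −78 °C) is alkylated by 11 to give the silyl alkyne F16, and K2CO3/MeOH gives the terminal alkyne F17. Zr-catalysed carboalumination (Me3Al, Cp2ZrCl2 cat., CH2Cl2) followed by (CH2O)n adds the methyl and hydroxymethyl groups syn across the alkyne and gives 14 with E geometry.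

**Further compounds**
F1 | step 29 | {(2S,3S)-3-[(3R)-3,8-dimethyl-4-methylidenenon-7-en-1-yl]-3-methyloxiran-2-yl}methanol | C=C(CCC=C(C)C)[C@H](C)CC[C@]1(C)O[C@H]1CO
F2 | step 29 | (2S,3R,6R)-3,6,11-trimethyl-7-methylidenedodec-10-ene-1,2,3-triol | C=C(CCC=C(C)C)[C@H](C)CC[C@@](C)(O)[C@@H](O)CO
F3 | step 29 | (2S,3R,6R)-2,3-dihydroxy-3,6,11-trimethyl-7-methylidenedodec-10-en-1-yl 4-methylbenzenesulfonate | C=C(CCC=C(C)C)[C@H](C)CC[C@@](C)(O)[C@@H](O)COS(=O)(=O)c1ccc(C)cc1
F4 | step 29 | (2R,5R)-5,10-dimethyl-6-methylidene-2-[(2S)-oxiran-2-yl]undec-9-en-2-ol | C=C(CCC=C(C)C)[C@H](C)CC[C@@](C)(O)[C@@H]1CO1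
F5 | step 29 | (3S,6E,10E,14S,15R,18R)-2,3,6,10,15,18,23-heptamethyl-19-methylidene-12-(phenylsulfonyl)tetracosa-1,6,10,22-tetraene-14,15-diol (both C12 epimers) | C=C(CCC=C(C)C)[C@H](C)CC[C@@](C)(O)[C@@H](O)CC(/C=C(\C)CC/C=C(\C)CC[C@H](C)C(=C)C)S(=O)(=O)c1ccccc1
F6 | step 29 | (3S,6E,10E,14S,15R,18R)-2,3,6,10,15,18,23-heptamethyl-19-methylidenetetracosa-1,6,10,22-tetraene-14,15-diol | C=C(CCC=C(C)C)[C@H](C)CC[C@@](C)(O)[C@@H](O)CC/C=C(\C)CC/C=C(\C)CC[C@H](C)C(=C)C
F7 | step 29 | (3S,6E,10E,14S,15R,18R)-15-hydroxy-2,3,6,10,15,18,23-heptamethyl-19-methylidenetetracosa-1,6,10,22-tetraen-14-yl methanesulfonate | C=C(CCC=C(C)C)[C@H](C)CC[C@@](C)(O)[C@@H](OS(C)(=O)=O)CC/C=C(\C)CC/C=C(\C)CC[C@H](C)C(=C)C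
F8 | step 30 | (E)-tert-butyl{[4-(tert-butyldimethylsilyloxy)-2-methylbut-2-en-1-yl]oxy}diphenylsilane | CC(C)(C)[Si](C)(C)OC/C=C(\C)CO[Si](c1ccccc1)(c1ccccc1)C(C)(C)C
F9 | step 30 | (E)-4-[(tert-butyldiphenylsilyl)oxy]-3-methylbut-2-en-1-ol | OC/C=C(\C)CO[Si](c1ccccc1)(c1ccccc1)C(C)(C)C
F10 | step 30 | (E)-[(4-bromo-2-methylbut-2-en-1-yl)oxy](tert-butyl)diphenylsilane | BrC/C=C(\C)CO[Si](c1ccccc1)(c1ccccc1)C(C)(C)C
F11 | step 30 | tert-butyl{[(2E,6E,10E,14S)-2,7,11,14,15-pentamethyl-5-(phenylsulfonyl)hexadeca-2,6,10,15-tetraen-1-yl]oxy}diphenylsilane (both C5 epimers) | C=C(C)[C@@H](C)CC/C(C)=C/CC/C(C)=C/C(C/C=C(\C)CO[Si](c1ccccc1)(c1ccccc1)C(C)(C)C)S(=O)(=O)c1ccccc1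
F12 | step 30 | tert-butyl{[(2E,6E,10E,14S)-2,7,11,14,15-pentamethylhexadeca-2,6,10,15-tetraen-1-yl]oxy}diphenylsilane | C=C(C)[C@@H](C)CC/C(C)=C/CC/C(C)=C/CC/C=C(\C)CO[Si](c1ccccc1)(c1ccccc1)C(C)(C)C
F13 | step 30 | (2E,6E,10E,14S)-2,7,11,14,15-pentamethylhexadeca-2,6,10,15-tetraen-1-ol | C=C(C)[C@@H](C)CC/C(C)=C/CC/C(C)=C/CC/C=C(\C)CO
F14 | step 30 | {(2R,3R)-2-methyl-3-[(3E,7E,11S)-4,8,11,12-tetramethyltrideca-3,7,12-trien-1-yl]oxiran-2-yl}methanol | C=C(C)[C@@H](C)CC/C(C)=C/CC/C(C)=C/CC[C@H]1O[C@]1(C)CO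
F15 | step 30 | {(2R,3R)-2-methyl-3-[(3E,7E,11S)-4,8,11,12-tetramethyltrideca-3,7,12-trien-1-yl]oxiran-2-yl}methyl trifluoromethanesulfonate | C=C(C)[C@@H](C)CC/C(C)=C/CC/C(C)=C/CC[C@H]1O[C@]1(C)COS(=O)(=O)C(F)(F)F
F16 | step 10 | (S)-(5,6-dimethylhept-6-en-1-yn-1-yl)trimethylsilane | C=C(C)[C@@H](C)CCC#C[Si](C)(C)C
F17 | step 10 | (S)-5,6-dimethylhept-6-en-1-yne | C=C(C)[C@@H](C)CCC#C
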